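**The target by carbonyl-ene closure of ring A: design of the route**

Core numbering is used throughout, also for the monocyclic ring-B compounds: C1 bridgehead CH, C2 CHOH, C3 CHN, C4 CH2, C5 bridgehead C–OH, C6–C7 epoxide, C8 CHOH, C9 ketone. Ring A is C1–C2–C3–C4–C5–C9 and ring B is C1–C8–C7–C6–C5–C9. "Exo" means the face of a ring turned away from the other ring.

## The problem

The target 31 is a bicyclo[3.3.1]nonan-9-one in which rings A and B share the C1–C9–C5 bridge, with an (E)-7-oxododec-2-enamide on the C3 nitrogen. The core carries seven stereocentres (C1, C2, C3, C5, C6, C7, C8). The bridgeheads C1 and C5 are tied to each other by the bicycle, and every heteroatom on C2, C3, C6, C7 and C8 lies on the exo face of its ring. Once the bicycle exists, its shape can therefore steer reagents to C2/C3 and C6/C7, but C8 has to be in place earlier, because it is the centre that tells C1, and through C1 also C5, which way to close. The compound is fragile: the C2 and C8 hydroxyls are both β to the C9 ketone with the C1–C2 and C1–C8 bonds aligned for retro-aldol cleavage, C5–OH/C9=O is an α-ketol, the epoxide sits between two carbinols, and the side chain is a Michael acceptor. Both α-carbons of the C9 ketone are bridgeheads, so ring B cannot be functionalised from that ketone after the bicycle is closed; the C6–C7 oxidation must be prepared beforehand. The enabling feature is that the tertiary carbinol C5 lies 1,3 to C1 across C9, that C4 is a bare methylene, and that C2 and C3 carry cis oxygen and nitrogen. An allyl group on C1 of a ring-B cyclohexanone whose ketone is C5 can thus close ring A through C4–C5 by a carbonyl-ene reaction, which creates the C5 hydroxyl and leaves a C2=C3 alkene exactly where the amino alcohol is needed.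

## Retrosynthesis

**Amide bond.** The N–C(acyl) bond of 31 is cut first, giving amino triol 23 and (E)-7-oxododec-2-enoic acid 29. This keeps the enamide and its ketone away from all osmium, vanadium and hydrogenation chemistry. The forward reaction must acylate nitrogen selectively under near-neutral conditions. Acid 29 is cut at its C2=C3 bond, in the cross-metathesis sense, to undec-1-en-6-one 27 and acrylic acid 28, and 27 at its ketone to hex-5-enenitrile 24 and pentylmagnesium bromide 25.

**C3–N and C2–O.** Both bonds are exo and cis on neighbouring carbons, so they are cut together: 23 comes from carbamate 22, and 22 from alkene 18 by syn-aminohydroxylation with the nitrogen source 21, itself made from benzyl N-hydroxycarbamate 19 and 4-chlorobenzoyl chloride 20. Epoxide opening would give the trans relationship and is ruled out. Precursor 18 has a single alkene. The forward step must attack the exo face and put nitrogen on C3.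

**Epoxide.** The two C–O bonds of the epoxide in 18 are cut to give dienone 16 and tert-butyl hydroperoxide 17. The pseudoaxial allylic C8 hydroxyl of 16 is on the exo face and cis to the epoxide to be formed. This director is preferred to the bridgehead C5 hydroxyl, whose C–O bond lies nearly in the plane of C6=C7, and to an undirected peracid, which would favour the more electron-rich C2=C3. Dienone 16 comes from its silyl ether 15. The forward step must distinguish two cis-disubstituted alkenes.

**C9 ketone and C6=C7.** The ketone of 15 is taken back to the carbinol in diene diol 14, and the C6=C7 alkene of 14 to the C6 selenide 12, through selenoxide 13. A selenide is the only practical handle, because it can be placed α to C5 while C5 is still a ketone. C5 is quaternary in 12, so elimination can only run toward C7.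

**C4–C5 (key disconnection).** Diol 12, which forms through its C9 silyl ether 11, is cut at C4–C5 in the ene sense to the monocyclic ketone 10. Cutting C1–C2 or C1–C8 instead (aldol sense) would lead back to retro-aldol-prone polycarbonyl chains. The ene cut removes ring A entirely, leaves a cyclohexanone with contiguous substituents, fixes C5 from C1, and gives the C2=C3 alkene for free. The forward step needs the allyl group axial over the C5 carbonyl and proton loss from C2.

**Ring B substituents.** Ketone 10 is cut at C6–Se to the silyloxy ketone 7 and phenylselenyl chloride 8, through enolate 9. Ketone 7 is cut at C9–O to enol ether 4 and 3-chloroperbenzoic acid 5, through epoxide 6. Enol ether 4 is cut at the C1–allyl bond to enone 1, allylmagnesium bromide 2 and chlorotrimethylsilane 3. Each forward step is steered by the neighbouring centre: C8 directs C1, and C1 directs C9.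

## Roads not taken

**Alternative 1: two-directional double aldol.** The bicycle is cut at C1–C2 and C1–C8, which opens both rings to the acyclic keto dialdehyde A1, a tertiary carbinol (C5) bearing an acetyl group and two (Z)-enal arms. Soft enolisation of the methyl ketone with MgBr2·OEt2 and a tertiary amine would let C1 add to one aldehyde and then the other, giving the meso dienediol A2.
- Merits: one operation delivers both rings, the C9 ketone, the C2, C5 and C8 oxygens and both ring alkenes. Nothing in the chosen plan matches this economy.
- Weak points:
  - Each arm of A1 is a γ-hydroxy (Z)-enal that can close to a lactol and aromatise to a furan, and (Z)-enals isomerise under amines.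
  - The second aldol must close a bridged ring at an already substituted carbon, and both aldols are reversible.
  - A2 is meso, so the absolute configuration and the distinction between rings A and B must come from a later desymmetrisation.
  - The ring-A alkene of A2 is C3=C4, so nitrogen must go to C3 with hydrogen to C4, which is a directed hydroamination and not a syn-aminohydroxylation.
- Comparison: if A1 could be handled, this road would reach a core more oxidised than 14 in far fewer steps. The chosen plan sets against that an absolute configuration carried from 1, rings that differ from step 1 on, and intermediates that are ordinary cyclohexanones.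

**Alternative 2: nitrogen last by nitrene insertion.** Only C3–N is cut. The starting point is the primary carbamate A3, which has the carbamoyl group on O2 of an otherwise complete, silyl-protected core. PhI(OAc)2 and catalytic Rh2(esp)2 would turn it into a rhodium-bound nitrene, and insertion of that nitrene into the exo C3–H bond would give the cis-fused oxazolidinone A4.
- Merits: the five-membered ring fixes nitrogen on C3 and the insertion proceeds with retention, so regiochemistry and configuration are better controlled than in the intermolecular aminohydroxylation of step 10.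
- Weak points:
  - It is an endgame tactic and does not build the skeleton; ring A of A3, with C2–O and saturated C3–C4, must come from another C–C bond formation.
  - The nitrene must prefer the secondary C3–H over the C1–H on the other side of C2 and must tolerate the epoxide.
  - Opening A4 needs hydroxide or extra activation steps, which is hazardous next to two β-hydroxy ketone relationships.
  - Two additional silyl ethers have to be carried and removed.
- Comparison: this road is better at placing nitrogen. The chosen plan sets against it that the ene reaction leaves the alkene through which nitrogen and oxygen arrive together in one step.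

**Alternative 3: Michael–aldol annulation.** C4–C5 and C1–C2 are cut, so ring A comes from acrolein A6 and the ring-B β-keto ester A5. A cinchona-derived amine would catalyse Michael addition through C5 and then aldol closure from C1, giving the bicyclic keto ester A7.
- Merits: it is catalytic, enantioselective and run in one flask from cheap materials. This annulation is one of the best-precedented entries to bicyclo[3.3.1]nonanes and is more dependable than an ene reaction of a ketone with a monosubstituted alkene.
- Weak points:
  - C5 of A7 ends up with a carbomethoxy group where the target has a hydroxyl, and exchanging a bridgehead carbon for oxygen is long and harsh.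
  - A5 is a β,γ-unsaturated β-keto ester that readily slips into conjugation.
  - C8 has no oxygen and C3 no nitrogen, so two later C–H oxidations are needed.
- Comparison: the key step is safer than step 4. The chosen plan sets against it that its key step makes the C5–O bond itself, leaves C2=C3 for the amino alcohol, and has the C8 oxygen from the start.

Key step: step 4

## Route

Remark: enone 1 is taken as a purchasable, enantiopure building block.
Remark: the C6 configuration drawn for 10–13 is the one expected from axial selenenylation; it is erased in step 5.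

Step 1
Reactants: 1 (R)-4-(tert-butyldimethylsilyloxy)cyclohex-2-en-1-one; 2 allylmagnesium bromide; 3 chlorotrimethylsilane
Product: 4 trans-3-allyl-4-(tert-butyldimethylsilyloxy)-1-(trimethylsilyloxy)cyclohex-1-ene
Conditions: 2 (1.5 equiv), CuBr·SMe2 (1.5 equiv), LiCl, 3 (2 equiv), THF, −78 °C; Et3N then pentane work-up
Reagents that add atoms: allylmagnesium bromide C=CC[Mg]Br; chlorotrimethylsilane C[Si](C)(C)Cl
Why: Copper-mediated conjugate allylation accelerated by the silyl chloride; the allylcopper adds to C1 on the face opposite the neighbouring C8 silyl ether (allyl trans to OTBS), and the enolate is trapped on oxygen so that the enol double bond points toward C9.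

Step 2
Reactants: 4 trans-3-allyl-4-(tert-butyldimethylsilyloxy)-1-(trimethylsilyloxy)cyclohex-1-ene; 5 3-chloroperbenzoic acid
Product: 7 3-allyl-4-(tert-butyldimethylsilyloxy)-2-(trimethylsilyloxy)cyclohexan-1-one (C9 silyloxy trans to allyl), via siloxy epoxide 6 (not isolated)
Conditions: 5 (1.05 equiv), NaHCO3, CH2Cl2, −20 → 0 °C; chromatography on Et3N-deactivated silica
Reagents that add atoms: 3-chloroperbenzoic acid OOC(=O)c1cccc(Cl)c1
Why: Rubottom oxidation; the electron-rich enol ether is epoxidised far faster than the terminal alkene and on the face away from the C1 allyl group, and epoxide 6 opens with 1,4-silyl shift to the α-silyloxy ketone. The C9 centre (oxygen trans to allyl, cis to O8) is later erased by oxidation.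

Step 3
Reactants: 7 3-allyl-4-(tert-butyldimethylsilyloxy)-2-(trimethylsilyloxy)cyclohexan-1-one; 8 phenylselenyl chloride
Product: 10 3-allyl-4-(tert-butyldimethylsilyloxy)-6-(phenylselanyl)-2-(trimethylsilyloxy)cyclohexan-1-one (selenium cis to allyl), via lithium enolate 9 (not isolated)
Conditions: LiN(iPr)2 (1.1 equiv), THF, −78 °C; then 8 (1.0 equiv), −78 °C
Reagents that add atoms: phenylselenyl chloride Cl[Se]c1ccccc1
Why: Kinetic enolate selenenylation; the amide base removes a proton from the open C6 methylene and not from the silyloxy-bearing C9 methine, and axial attack of the electrophile on enolate 9 anti to the C8 silyl ether should place selenium cis to the allyl group. The C6 configuration has no bearing on the target.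

Step 4
Reactants: 10 3-allyl-4-(tert-butyldimethylsilyloxy)-6-(phenylselanyl)-2-(trimethylsilyloxy)cyclohexan-1-one
Product: 12 8-exo-(tert-butyldimethylsilyloxy)-6-endo-(phenylselanyl)bicyclo[3.3.1]non-2-ene-5,9-diol (C9 hydroxyl over ring B), via ene adduct silyl ether 11 (not isolated)
Conditions: Me2AlCl (1.5 equiv), CH2Cl2, −78 → 0 °C; then 1 M HCl, THF, 0 °C
Reagents that add atoms: none
Why: Me2AlCl binds the C5 carbonyl oxygen; in the chair of 10 that carries the allyl group axial (C8 and C9 silyloxy groups axial on the other face, selenium equatorial) the terminal alkene carbon C4 lies over C5 and bonds to it while a C2 hydrogen passes to the aluminium-bound oxygen, so that the C4–C5 bond, the C5 carbinol and the C2=C3 alkene arise together. The closest known reaction type is the alkylaluminium-chloride-promoted intramolecular carbonyl-ene (Prins-type) cyclisation of δ,ε-unsaturated ketones with the tether on the allylic carbon, as used to turn 3-alkenylcyclohexanones into bridgehead bicyclo[3.3.1]nonanols. Ring A closes as a six-membered ring, exo at the carbonyl and endo at the alkene, bridging C1 and C5 in the 1,3-diaxial sense, and the hydrogen shift needs a boat-like array of the forming ring. The only new stereocentre, C5, is fixed by C1, because the three-atom tether can reach only the carbonyl face syn to the axial allyl group, and C1 was set trans to C8 in step 1. The step needs the allyl-axial chair, bonding at C4 and not C3, and loss of the C2 proton in preference to chloride capture or a transannular hydride shift at the developing C3 cation. The chair is kept accessible by silylating O9 (a free O9 would hold aluminium between O9 and the carbonyl in the allyl-equatorial chair, whereas the axial C9–O bond of the silyl ether lies anti to the incoming carbon and activates the ketone); bonding at C3 would give a strained bridged five-membered ring and a primary cation; and Me2AlCl is a weak chloride donor whose methyl groups remove the proton irreversibly as methane. Dilute acid on work-up then cleaves the labile C9 trimethylsilyl ether of 11 and leaves the C8 TBS ether.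

Step 5
Reactants: 12 8-exo-(tert-butyldimethylsilyloxy)-6-endo-(phenylselanyl)bicyclo[3.3.1]non-2-ene-5,9-diol; 5 3-chloroperbenzoic acid
Product: 14 8-exo-(tert-butyldimethylsilyloxy)bicyclo[3.3.1]nona-2,6-diene-5,9-diol, via selenoxide 13 (not isolated)
Conditions: 5 (1.05 equiv), CH2Cl2, −78 °C; then iPr2NH, −78 °C → rt
Reagents that add atoms: none
Why: Selenide oxidation and selenoxide syn-elimination; selenium is oxidised far faster than the C2=C3 alkene at −78 °C, and since C5 is quaternary only a C7 hydrogen can be removed, so the alkene forms as C6=C7. The amine buffers the 3-chlorobenzoic acid and so keeps the benzeneselenenic acid from adding back to the alkenes.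

Step 6
Reactants: 14 8-exo-(tert-butyldimethylsilyloxy)bicyclo[3.3.1]nona-2,6-diene-5,9-diol
Product: 15 8-exo-(tert-butyldimethylsilyloxy)-5-hydroxybicyclo[3.3.1]nona-2,6-dien-9-one
Conditions: IBX (2 equiv), DMSO, rt → 40 °C
Reagents that add atoms: none
Why: IBX oxidation of a secondary alcohol next to a tertiary one gives the α-hydroxy ketone without glycol cleavage; the tertiary C5 hydroxyl, the silyl ether and both alkenes are inert.

Step 7
Reactants: 15 8-exo-(tert-butyldimethylsilyloxy)-5-hydroxybicyclo[3.3.1]nona-2,6-dien-9-one
Product: 16 5,8-exo-dihydroxybicyclo[3.3.1]nona-2,6-dien-9-one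
Conditions: HF·pyridine, pyridine, THF, 0 °C → rt
Reagents that add atoms: none
Why: Fluoride cleavage of the TBS ether under buffered acidic conditions, which never generate an alkoxide β to the C9 ketone and so avoid retro-aldol opening.

Step 8
Reactants: 16 5,8-exo-dihydroxybicyclo[3.3.1]nona-2,6-dien-9-one; 17 tert-butyl hydroperoxide
Product: 18 6,7-exo-epoxy-5,8-exo-dihydroxybicyclo[3.3.1]non-2-en-9-one
Conditions: VO(acac)2 (5 mol %), 17 (1.5 equiv, decane), CH2Cl2, 0 °C → rt
Reagents that add atoms: tert-butyl hydroperoxide CC(C)(C)OO
Why: Vanadium-catalysed hydroxyl-directed epoxidation; the pseudoaxial allylic C8 hydroxyl sits on the exo face and delivers oxygen to C6=C7 on its own side, giving the exo epoxide cis to O8 and O5. C2=C3 is only homoallylic to this hydroxyl and out of its reach.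

Step 9
Reactants: 19 benzyl N-hydroxycarbamate; 20 4-chlorobenzoyl chloride
Product: 21 benzyl N-(4-chlorobenzoyloxy)carbamate
Conditions: Et3N (1.05 equiv), CH2Cl2, 0 °C
Reagents that add atoms: 4-chlorobenzoyl chloride ClC(=O)c1ccc(Cl)cc1
Why: O-acylation of an N-hydroxycarbamate by an aroyl chloride; this gives a bench-stable nitrogen source that also reoxidises osmium, so the aminohydroxylation can be run without base.

Step 10
Reactants: 18 6,7-exo-epoxy-5,8-exo-dihydroxybicyclo[3.3.1]non-2-en-9-one; 21 benzyl N-(4-chlorobenzoyloxy)carbamate
Product: 22 benzyl N-(6,7-exo-epoxy-2-exo,5,8-exo-trihydroxy-9-oxobicyclo[3.3.1]nonan-3-exo-yl)carbamate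
Conditions: K2OsO2(OH)4 (4 mol %), 21 (1.4 equiv), MeCN/H2O (8:1), rt
Reagents that add atoms: benzyl N-(4-chlorobenzoyloxy)carbamate O=C(OCc1ccccc1)NOC(=O)c1ccc(Cl)cc1; water O
Why: Osmium-catalysed syn-aminohydroxylation (Sharpless type, base-free variant); both bonds form on the exo face of ring A because the endo face is covered by ring B. The bulkier N-carbamoyl end should go to C3, whose exo position is equatorial and open, and oxygen to the axial exo site on C2 next to the bridgehead and nearer the electron-withdrawing C9 carbonyl.

Step 11
Reactants: 22 benzyl N-(6,7-exo-epoxy-2-exo,5,8-exo-trihydroxy-9-oxobicyclo[3.3.1]nonan-3-exo-yl)carbamate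
Product: 23 3-exo-amino-6,7-exo-epoxy-2-exo,5,8-exo-trihydroxybicyclo[3.3.1]nonan-9-one
Conditions: H2 (1 atm), Pd/C (10 wt %), EtOAc/MeOH, rt; filtered and used at once
Reagents that add atoms: none
Why: Hydrogenolysis of the benzyl carbamate under neutral conditions; no alkene remains in the core, and the epoxide, ketone and carbinols are not reduced under these conditions.

Step 12
Reactants: 24 hex-5-enenitrile; 25 pentylmagnesium bromide
Product: 27 undec-1-en-6-one, via magnesium ketimide 26 (not isolated)
Conditions: 25 (1.2 equiv), Et2O, 0 °C → reflux; then 2 M HCl, rt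
Reagents that add atoms: pentylmagnesium bromide CCCCC[Mg]Br; water O
Why: Grignard addition to a nitrile stops at the ketimide 26, which cannot add a second equivalent; acid hydrolysis releases the ketone.

Step 13
Reactants: 27 undec-1-en-6-one; 28 acrylic acid
Product: 29 (E)-7-oxododec-2-enoic acid
Conditions: 28 (3 equiv), second-generation Grubbs catalyst (H2IMes)(PCy3)Cl2Ru=CHPh (3 mol %), CH2Cl2, 40 °C
Reagents that add atoms: acrylic acid C=CC(=O)O
Why: Olefin cross-metathesis between a terminal alkene and an electron-poor acrylate partner favours the cross product and the E-alkene; the ketone is tolerated.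

Step 14
Reactants: 23 3-exo-amino-6,7-exo-epoxy-2-exo,5,8-exo-trihydroxybicyclo[3.3.1]nonan-9-one; 29 (E)-7-oxododec-2-enoic acid
Product: 31 target, via benzotriazolyl ester 30 (not isolated)
Conditions: 29, EDC·HCl (1.2 equiv), HOBt (1.2 equiv), CH2Cl2/DMF, 0 °C; then 23, N-methylmorpholine (1.2 equiv), 0 °C → rt
Reagents that add atoms: (E)-7-oxododec-2-enoic acid CCCCCC(=O)CCC/C=C/C(=O)O
Why: Carbodiimide/hydroxybenzotriazole amide coupling through active ester 30; the primary amine is acylated much faster than the secondary and tertiary hydroxyls, and the near-neutral medium spares the β-hydroxy ketone, the α-ketol and the epoxide.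

## Compound list

1 | (R)-4-(tert-butyldimethylsilyloxy)cyclohex-2-en-1-one | O=C1C=C[C@H](O[Si](C)(C)C(C)(C)C)CC1 | starting material
2 | allylmagnesium bromide | C=CC[Mg]Br | starting material
3 | chlorotrimethylsilane | C[Si](C)(C)Cl | starting material
4 | trans-3-allyl-4-(tert-butyldimethylsilyloxy)-1-(trimethylsilyloxy)cyclohex-1-ene (C5 enol ether toward C9; C1 allyl trans to C8 OTBS) | C[Si](C)(C)OC1=C[C@@H](CC=C)[C@H](O[Si](C)(C)C(C)(C)C)CC1 | intermediate
5 | 3-chloroperbenzoic acid | OOC(=O)c1cccc(Cl)c1 | starting material
6 | C5–C9 epoxide of 4 (epoxide oxygen trans to allyl) | C[Si](C)(C)O[C@@]12O[C@@H]1[C@@H](CC=C)[C@H](O[Si](C)(C)C(C)(C)C)CC2 | intermediate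
7 | 3-allyl-4-(tert-butyldimethylsilyloxy)-2-(trimethylsilyloxy)cyclohexan-1-one (C5 ketone; C9 OTMS trans to C1 allyl, cis to C8 OTBS) | O=C1[C@H](O[Si](C)(C)C)[C@@H](CC=C)[C@H](O[Si](C)(C)C(C)(C)C)CC1 | intermediate
8 | phenylselenyl chloride | Cl[Se]c1ccccc1 | starting material
9 | lithium C5–C6 enolate of 7 | [Li]OC1=CC[C@@H](O[Si](C)(C)C(C)(C)C)[C@H](CC=C)[C@H]1O[Si](C)(C)C | intermediate
10 | 3-allyl-4-(tert-butyldimethylsilyloxy)-6-(phenylselanyl)-2-(trimethylsilyloxy)cyclohexan-1-one (C6 selenium cis to C1 allyl, trans to C8 OTBS) | O=C1[C@H]([Se]c2ccccc2)C[C@@H](O[Si](C)(C)C(C)(C)C)[C@H](CC=C)[C@H]1O[Si](C)(C)C | intermediate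
11 | 8-exo-(tert-butyldimethylsilyloxy)-6-endo-(phenylselanyl)-9-(trimethylsilyloxy)bicyclo[3.3.1]non-2-en-5-ol (O9 over ring B) | O[C@@]12CC=C[C@@H]([C@H](O[Si](C)(C)C(C)(C)C)C[C@H]1[Se]c1ccccc1)[C@H]2O[Si](C)(C)C | intermediate
12 | 8-exo-(tert-butyldimethylsilyloxy)-6-endo-(phenylselanyl)bicyclo[3.3.1]non-2-ene-5,9-diol | O[C@@]12CC=C[C@@H]([C@H](O[Si](C)(C)C(C)(C)C)C[C@H]1[Se]c1ccccc1)[C@H]2O | intermediate
13 | selenoxide of 12 | O[C@@]12CC=C[C@@H]([C@H](O[Si](C)(C)C(C)(C)C)C[C@H]1[Se](=O)c1ccccc1)[C@H]2O | intermediate
14 | 8-exo-(tert-butyldimethylsilyloxy)bicyclo[3.3.1]nona-2,6-diene-5,9-diol | O[C@@]12CC=C[C@@H]([C@H](O[Si](C)(C)C(C)(C)C)C=C1)[C@H]2O | intermediate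
15 | 8-exo-(tert-butyldimethylsilyloxy)-5-hydroxybicyclo[3.3.1]nona-2,6-dien-9-one | O[C@@]12CC=C[C@@H]([C@H](O[Si](C)(C)C(C)(C)C)C=C1)C2=O | intermediate
16 | 5,8-exo-dihydroxybicyclo[3.3.1]nona-2,6-dien-9-one | O[C@@]12CC=C[C@@H]([C@H](O)C=C1)C2=O | intermediate
17 | tert-butyl hydroperoxide | CC(C)(C)OO | starting material
18 | 6,7-exo-epoxy-5,8-exo-dihydroxybicyclo[3.3.1]non-2-en-9-one | O[C@@]12CC=C[C@@H]([C@H](O)[C@@H]3O[C@@H]31)C2=O | intermediate
19 | benzyl N-hydroxycarbamate | ONC(=O)OCc1ccccc1 | starting material
20 | 4-chlorobenzoyl chloride | ClC(=O)c1ccc(Cl)cc1 | starting material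
21 | benzyl N-(4-chlorobenzoyloxy)carbamate | O=C(OCc1ccccc1)NOC(=O)c1ccc(Cl)cc1 | intermediate
22 | benzyl N-(6,7-exo-epoxy-2-exo,5,8-exo-trihydroxy-9-oxobicyclo[3.3.1]nonan-3-exo-yl)carbamate | O=C(OCc1ccccc1)N[C@H]1C[C@@]2(O)C(=O)[C@H]([C@H](O)[C@@H]3O[C@@H]32)[C@H]1O | intermediate
23 | 3-exo-amino-6,7-exo-epoxy-2-exo,5,8-exo-trihydroxybicyclo[3.3.1]nonan-9-one | N[C@H]1C[C@@]2(O)C(=O)[C@H]([C@H](O)[C@@H]3O[C@@H]32)[C@H]1O | intermediate
24 | hex-5-enenitrile | C=CCCCC#N | starting material
25 | pentylmagnesium bromide | CCCCC[Mg]Br | starting material
26 | N-(bromomagnesio)undec-1-en-6-imine | CCCCCC(=N[Mg]Br)CCCC=C | intermediate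
27 | undec-1-en-6-one | CCCCCC(=O)CCCC=C | intermediate
28 | acrylic acid | C=CC(=O)O | starting material
29 | (E)-7-oxododec-2-enoic acid | CCCCCC(=O)CCC/C=C/C(=O)O | intermediate
30 | benzotriazol-1-yl (E)-7-oxododec-2-enoate | CCCCCC(=O)CCC/C=C/C(=O)On1nnc2ccccc12 | intermediate
31 | target | CCCCCC(=O)CCC/C=C/C(=O)N[C@H]1C[C@@]2(O)C(=O)[C@H]([C@H](O)[C@@H]3O[C@@H]32)[C@H]1O | target

## Step count and risks

Total: 14 steps. Longest linear sequence: 11 steps (steps 1–8, 10, 11, 14). Steps 9, 12 and 13 make the nitrogen source and the side-chain acid.

**Step 4 (key step).** The pairing of a ketone with a monosubstituted alkene is at the unreactive end of carbonyl-ene chemistry, and the reactive chair of 10 holds three axial groups, the two silyloxy groups among them 1,3-diaxial to each other. The likely failure is no conversion under mild Lewis acid and, under stronger acid, diversion of the developing C3 cation into chloride capture or a transannular hydride shift from C7, or loss of the silyl ethers.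

The fallback closes ring A by metathesis at C2=C3 after making C4–C5 by intermolecular allylation. It sets out from 1 and returns at 14. Enone 1 takes up a vinyl group (vinylmagnesium bromide, CuBr·SMe2, LiCl, chlorotrimethylsilane) to give the vinyl silyl enol ether F1, and Rubottom oxidation gives the α-silyloxy ketone F2. Selenenylation at C6 gives the selanyl ketone F3, which is oxidised with H2O2/pyridine and eliminates to the enone F4. Allylmagnesium bromide with CeCl3 adds to the enone carbonyl anti to the C9 silyloxy group to give the tertiary carbinol F5, with allyl cis to vinyl; this facial preference is expected but would have to be confirmed, and only the cis adduct can cyclise. Ring-closing metathesis with the second-generation Grubbs catalyst (H2IMes)(PCy3)Cl2Ru=CHPh joins the vinyl and allyl termini as C2=C3 to give the bicyclic diene silyl ether F6, and dilute acid removes the C9 trimethylsilyl group and gives 14.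

**Step 8.** Directed epoxidation may lose chemoselectivity (oxidation at C2=C3), or the peroxovanadium species may cleave the α-ketol oxidatively. The fallback epoxidises before the ketone exists, using the C9 hydroxyl as director. It sets out from 14 and returns at 18. VO(acac)2/tert-butyl hydroperoxide on 14 is directed by the axial homoallylic C9 hydroxyl, which lies directly over the exo face of C6=C7, and gives the epoxy diol F7. IBX oxidation gives the epoxy ketone F8, and HF·pyridine gives 18.

**Step 10.** Both alkene carbons are secondary, so part of the nitrogen may go to C2. Turnover may also be slow at the hindered osmium azaglycolate, and the free β-hydroxy ketone may undergo retro-aldol opening. The fallback carries the C8 TBS ether through the aminohydroxylation, where it screens the C1/C2 side and removes the free β-hydroxy ketone. It sets out from 14 and returns at 22. It follows the step 8 fallback through the epoxy diol F7 and the epoxy ketone F8; aminohydroxylation of F8 under the osmium conditions of step 10 gives the silyl-protected carbamate F9, and HF·pyridine gives 22.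

**Step 3.** Proton exchange between enolate 9 and product can lead to double selenenylation or C6 epimer mixtures, and the C9 trimethylsilyl ether may be lost on work-up. The fallback separates enolisation from selenenylation. It sets out from 7 and returns at 10. The kinetic enolate is trapped with chlorotrimethylsilane and isolated as the bis-silyl enol ether F10, which as a neutral nucleophile reacts with phenylselenyl chloride at −78 °C to give 10.

## Further compounds

F1 | step 4 | trans-4-(tert-butyldimethylsilyloxy)-1-(trimethylsilyloxy)-3-vinylcyclohex-1-ene | C[Si](C)(C)OC1=C[C@@H](C=C)[C@H](O[Si](C)(C)C(C)(C)C)CC1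
F2 | step 4 | 4-(tert-butyldimethylsilyloxy)-2-(trimethylsilyloxy)-3-vinylcyclohexan-1-one (C9 OTMS trans to vinyl) | O=C1[C@H](O[Si](C)(C)C)[C@@H](C=C)[C@H](O[Si](C)(C)C(C)(C)C)CC1
F3 | step 4 | 4-(tert-butyldimethylsilyloxy)-6-(phenylselanyl)-2-(trimethylsilyloxy)-3-vinylcyclohexan-1-one | O=C1[C@H]([Se]c2ccccc2)C[C@@H](O[Si](C)(C)C(C)(C)C)[C@H](C=C)[C@H]1O[Si](C)(C)C
F4 | step 4 | 4-(tert-butyldimethylsilyloxy)-6-(trimethylsilyloxy)-5-vinylcyclohex-2-en-1-one | O=C1C=C[C@@H](O[Si](C)(C)C(C)(C)C)[C@H](C=C)[C@H]1O[Si](C)(C)C
F5 | step 4 | 1-allyl-4-(tert-butyldimethylsilyloxy)-6-(trimethylsilyloxy)-5-vinylcyclohex-2-en-1-ol (allyl cis to vinyl) | C=CC[C@]1(O)C=C[C@@H](O[Si](C)(C)C(C)(C)C)[C@H](C=C)[C@H]1O[Si](C)(C)C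
F6 | step 4 | 8-exo-(tert-butyldimethylsilyloxy)-9-(trimethylsilyloxy)bicyclo[3.3.1]nona-2,6-dien-5-ol | O[C@@]12CC=C[C@@H]([C@H](O[Si](C)(C)C(C)(C)C)C=C1)[C@H]2O[Si](C)(C)C
F7 | step 8 | 8-exo-(tert-butyldimethylsilyloxy)-6,7-exo-epoxybicyclo[3.3.1]non-2-ene-5,9-diol | O[C@@]12CC=C[C@@H]([C@H](O[Si](C)(C)C(C)(C)C)[C@@H]3O[C@@H]31)[C@H]2O
F8 | step 8 | 8-exo-(tert-butyldimethylsilyloxy)-6,7-exo-epoxy-5-hydroxybicyclo[3.3.1]non-2-en-9-one | O[C@@]12CC=C[C@@H]([C@H](O[Si](C)(C)C(C)(C)C)[C@@H]3O[C@@H]31)C2=O
F9 | step 10 | benzyl N-[8-exo-(tert-butyldimethylsilyloxy)-6,7-exo-epoxy-2-exo,5-dihydroxy-9-oxobicyclo[3.3.1]nonan-3-exo-yl]carbamate | O=C(OCc1ccccc1)N[C@H]1C[C@@]2(O)C(=O)[C@H]([C@H](O[Si](C)(C)C(C)(C)C)[C@@H]3O[C@@H]32)[C@H]1O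
F10 | step 3 | 5-allyl-4-(tert-butyldimethylsilyloxy)-1,6-bis(trimethylsilyloxy)cyclohex-1-ene (C5–C6 enol ether of 7) | C[Si](C)(C)OC1=CC[C@@H](O[Si](C)(C)C(C)(C)C)[C@H](CC=C)[C@H]1O[Si](C)(C)C
A1 | alternative 1 | (2Z,5Z)-4-acetyl-4-hydroxyhepta-2,5-dienedial | CC(=O)C(O)(/C=C\C=O)/C=C\C=O
A2 | alternative 1 | meso 2,5,8-trihydroxybicyclo[3.3.1]nona-3,6-dien-9-one | O[C@@]12C=C[C@H](O)[C@@H]([C@H](O)C=C1)C2=O
A3 | alternative 2 | C2 primary carbamate of the 5-O-triethylsilyl, 8-O-tert-butyldimethylsilyl 6,7-epoxy core | C1C[C@@]2(O[Si](CC)(CC)CC)C(=O)[C@H]([C@H](O[Si](C)(C)C(C)(C)C)[C@@H]3O[C@@H]32)[C@H]1OC(N)=O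
A4 | alternative 2 | C2,C3-fused oxazolidinone of the complete core | O=C1N[C@H]2C[C@@]3(O[Si](CC)(CC)CC)C(=O)[C@H]([C@H](O[Si](C)(C)C(C)(C)C)[C@@H]4O[C@@H]43)[C@H]2O1
A5 | alternative 3 | methyl 6-oxocyclohex-2-ene-1-carboxylate | COC(=O)C1C=CCCC1=O
A6 | alternative 3 | acrolein | C=CC=O
A7 | alternative 3 | methyl 2-hydroxy-9-oxobicyclo[3.3.1]non-6-ene-5-carboxylate (core numbering) | C1C[C@@]2(C(=O)OC)C(=O)[C@H](CC=C2)[C@H]1O
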